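If the new flasks differed in nothing but temperature, I wanted a way to turn hours at one temperature into hours at another.

| flask | starting material | partner | temperature | remark | time |
|---|---|---|---|---|---|
| zeta | 0.10 M | 0.60 equiv | 54 °C | run made earlier |  |
| eta | 0.10 M | 2.4 equiv | 95 °C | run made earlier |  |
| Saturday's | 0.10 M | 1.20 equiv | 110 °C |  | 3.0 h |
| Wednesday's | 0.10 M | 1.20 equiv | 60 °C |  | 3.0 h |
| Monday's | 0.10 M | 1.20 equiv | 85 °C |  | 3.0 h |
| Friday's | 0.10 M | 1.20 equiv | 35 °C |  | 3.0 h |

- zeta (time / h: target / %): 6.00: 0.4; 20.0: 1.5; 40.0: 6.6; 60.0: 15.0
- eta (time / h: target / %): 0.500: 21.1; 1.33: 64.8; 3.00: 88.5; 8.00: 93.1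

(each reading ± 0.5 percentage points)

- a reading or a percentage of target counts all its forms, free or not

1. the flask with the highest amount of target, in percent of the starting material charged ("all alike" if they lie within 1.5 percentage points) (Saturday's / Wednesday's / Monday's / Friday's / all alike)
2. final target, as a percentage of the starting material charged, in Saturday's
3. final target, as a percentage of the starting material charged, in Wednesday's
4. final target, as a percentage of the starting material charged, in Monday's
5. final target, as a percentage of the starting material charged, in Friday's

The zeta run looked impossible at first. Between 20.0 h and 60.0 h the time grew by a factor of 3.00, yet target grew ten times, which is more, whereas a single first-order step gives at most the time factor. So target waited on something that had to build up first, an induction period, and I took target as growing with a power of time. Those two readings, each with a scatter of 0.5 percentage points, put that power at 2.10.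

On the same power, I reckoned that the eta run stood at zeta's 15.0% at 0.425 h, so the clock ran faster by a factor of 141 from the zeta run at 54 °C to the eta run at 95 °C. Put into an Arrhenius factor, this gave 121 kJ mol⁻¹, which I called the clock energy: the energy that converts hours at one temperature into hours at another. The partner differed between those runs, so the figure carries that change too.

By this clock, Wednesday's 3.0 h counted as 6.68 h of zeta, giving 0.151%, and Friday's counted as 0.194 h, giving <0.001%. Monday's counted as 0.996 h of eta, and a straight line between eta's first two readings gave 47.2%. Saturday's counted as 14.1 h, later than eta's last reading, so I took that reading, 93.1%, and named Saturday's the richest.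

The forecast named Saturday's, with 92%, 0.3%, 36% and 0.01% for Saturday's, Wednesday's, Monday's and Friday's, “complete in 3 h, near the plateau” for Saturday's, and its Monday's figure stood lower than mine.

Saturday's held the most: Saturday's 78.4%, Wednesday's 0.104%, Monday's 42.7%, Friday's 0%.

    starting material + open intermediate → side product (k = 0.00200 M⁻¹ s⁻¹, Ea = 78.0 kJ mol⁻¹)
    crystals ⇌ target, rate k2*(cs2 - [target]) while solid is left; crystals form when [target] > cs2 (solubility = 14.0 mM, k = 0.0180 s⁻¹)
    starting material → open intermediate (k = 0.00140 s⁻¹, Ea = 119 kJ mol⁻¹)
    partner → second intermediate (k = 0.00220 s⁻¹, Ea = 119 kJ mol⁻¹)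
    open intermediate + second intermediate ⇌ target (K = 23.0 M⁻¹, k = 0.0300 M⁻¹ s⁻¹, Ea = 85.0 kJ mol⁻¹, ΔH = −60.0 kJ mol⁻¹)
    (constants at 110 °C)

Saturday's target stood at 78.2% at 1.50 h and 78.4% at 30.0 h, 15 points under my figure. Used once more, the clock made Wednesday's 30.0 h into 66.8 h of zeta and 18.8% of target, where Wednesday's held 23.8%. It made Friday's 30.0 h into 1.94 h and 0.0111%, where Friday's held 0.00856%.

The numbers in the tables come from a simulation with constants of no real substance; scatter was added.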